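## Retrosynthetic overview

1. Target ⇐ its tetrakis(methoxymethyl) ether; the acetals are cleaved last, with no skeletal change.
2. Ring C is the only ring that is built, and it is built last. Its O1–C2 and C3–OH bonds form together by oxidative oxa-cyclisation (Algar–Flynn–Oyamada) of a 2'-hydroxychalcone. The chalcone comes from aldol condensation of a ring A acetophenone that already carries the finished side chain with a ring B aldehyde.
3. Side-chain tertiary alcohol ⇐ γ,δ-unsaturated trifluoroethyl ester + 2 MeMgBr.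
4. Stereocentre, isopropenyl group and three-carbon arm ⇐ one enantioselective ene reaction of a C-prenyl group with an acrylate (new).
5. C-Prenyl acetophenone ⇐ 2,4,6-trihydroxyacetophenone + prenyl bromide. Rings A and B are bought.

The oxazaborolidine is used as the enantiomer that delivers the (R) stereocentre (model in step 3); both enantiomers of the catalyst are equally available.

## Route

**Step 1**
Reactants: 1 2,4,6-trihydroxyacetophenone; 2 prenyl bromide (1-bromo-3-methylbut-2-ene)
Product: 3 1-[2,4,6-trihydroxy-3-(3-methylbut-2-en-1-yl)phenyl]ethan-1-one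
Conditions: DBU (1.1 equiv), THF, 0 °C → rt, 24 h
Reagents that add atoms: none
Why: C-alkylation of the phloroacetophenone anion by the soft allylic bromide (Friedel–Crafts-type C-prenylation of an acylphloroglucinol); both free ring positions of 1 are equivalent, so only one mono-C-prenyl isomer can form, and one equivalent of bromide limits over-alkylation.

**Step 2**
Reactants: 3 1-[2,4,6-trihydroxy-3-(3-methylbut-2-en-1-yl)phenyl]ethan-1-one
Product: 4 1-[2-hydroxy-4,6-bis(methoxymethoxy)-3-(3-methylbut-2-en-1-yl)phenyl]ethan-1-one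
Conditions: MOMCl (2.2 equiv), iPr2NEt (3 equiv), CH2Cl2, 0 °C → rt
Reagents that add atoms: chloromethyl methyl ether (MOMCl), COCCl
Why: Williamson-type acetal etherification; the 4-OH and the less hindered 6-OH react, while the 2-OH, flanked by the prenyl group and held in the hydrogen bond to the acetyl group, stays free and later becomes O1.

**Step 3**
Reactants: 4 1-[2-hydroxy-4,6-bis(methoxymethoxy)-3-(3-methylbut-2-en-1-yl)phenyl]ethan-1-one; 5 2,2,2-trifluoroethyl acrylate
Product: 8 2,2,2-trifluoroethyl (4R)-4-{[3-acetyl-2-hydroxy-4,6-bis(methoxymethoxy)phenyl]methyl}-5-methylhex-5-enoate, via dimethylaluminium phenoxide of the prenyl ketone 6 (not isolated), via dimethylaluminium phenoxide of the ene adduct 7 (not isolated)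
Conditions: Me3Al (1.0 equiv), CH2Cl2, −78 → 0 °C; then 5 (2 equiv), 3,3-diphenyl-1-(2-methylphenyl)tetrahydro-1H,3H-pyrrolo[1,2-c][1,3,2]oxazaborole (C24H24BNO, 20 mol%, enantiomer giving the (R)-adduct) + AlBr3 (16 mol%), CH2Cl2, −78 → −30 °C; aq. potassium sodium tartrate
Reagents that add atoms: trimethylaluminium, C[Al](C)C (its AlMe2 unit is present only in 6 and 7)
Why: Proposed new method: a catalytic enantioselective acrylate ene (Alder-ene) reaction of a trisubstituted alkene. The AlBr3-activated oxazaborolidine binds the acrylate carbonyl (s-trans, one π-face covered by the aryl groups); the prenyl CH carbon attacks the acrylate β-carbon from the open face while a methyl hydrogen passes to the α-carbon through a closed six-membered transition state, so the C–C bond at the less substituted alkene carbon, the isopropenyl group and the (R) stereocentre (benzylic CH2 turned away from the catalyst) arise in one event. Pre-forming the chelated dimethylaluminium phenoxide 6 removes the acidic OH and ties up the basic aryl ketone. The closest known reactions are the achiral Me2AlCl- or EtAlCl2-promoted ene reaction of acrylates with trisubstituted alkenes and the enantioselective Diels–Alder and [2+2] cycloadditions of trifluoroethyl acrylate and allenoates with this catalyst class.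

**Step 4**
Reactants: 8 2,2,2-trifluoroethyl (4R)-4-{[3-acetyl-2-hydroxy-4,6-bis(methoxymethoxy)phenyl]methyl}-5-methylhex-5-enoate
Product: 10 1-{2-hydroxy-3-[(2R)-5-hydroxy-5-methyl-2-(prop-1-en-2-yl)hexyl]-4,6-bis(methoxymethoxy)phenyl}ethan-1-one, via methyl ketone 9 (not isolated)
Conditions: MeMgBr (4 equiv), THF, −40 → 0 °C; aq. NH4Cl
Reagents that add atoms: methylmagnesium bromide, C[Mg]Br
Why: Double Grignard addition to the activated ester through ketone 9 gives the tertiary alcohol, while the aryl ketone is shielded as its chelated bromomagnesium phenoxide between two ortho substituents; the stereocentre is not touched.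

**Step 5**
Reactants: 11 2,4-dihydroxybenzaldehyde
Product: 12 2,4-bis(methoxymethoxy)benzaldehyde
Conditions: MOMCl (3 equiv), iPr2NEt (4 equiv), CH2Cl2, 0 °C → rt
Reagents that add atoms: chloromethyl methyl ether (MOMCl), COCCl
Why: Standard Williamson-type MOM etherification of both phenols, giving a base-stable ring B aldehyde.

**Step 6**
Reactants: 10 1-{2-hydroxy-3-[(2R)-5-hydroxy-5-methyl-2-(prop-1-en-2-yl)hexyl]-4,6-bis(methoxymethoxy)phenyl}ethan-1-one; 12 2,4-bis(methoxymethoxy)benzaldehyde
Product: 15 2-[2,4-bis(methoxymethoxy)phenyl]-3-hydroxy-8-[(2R)-5-hydroxy-5-methyl-2-(prop-1-en-2-yl)hexyl]-5,7-bis(methoxymethoxy)-4H-chromen-4-one, via chalcone 13 (not isolated), via trans-dihydroflavonol 14 (not isolated)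
Conditions: 12 (1.2 equiv), KOH (12 equiv), EtOH/H2O 4:1, rt, 36 h; then MeOH, 30% aq. H2O2 (6 equiv), 0 °C → rt, 4 h
Reagents that add atoms: hydrogen peroxide, OO
Why: Claisen–Schmidt condensation gives the (E)-chalcone, then the Algar–Flynn–Oyamada reaction closes ring C: the 2'-phenoxide adds to the enone β-carbon (O1–C2 bond) as the enolate is hydroxylated by H2O2 (C3–O bond), and the dihydroflavonol is dehydrogenated in the same pot; because the free phenol is the one next to the side chain, the chain ends at C8, and the isolated alkene, tertiary alcohol and stereocentre are inert to alkaline peroxide.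

**Step 7**
Reactants: 15 2-[2,4-bis(methoxymethoxy)phenyl]-3-hydroxy-8-[(2R)-5-hydroxy-5-methyl-2-(prop-1-en-2-yl)hexyl]-5,7-bis(methoxymethoxy)-4H-chromen-4-one
Product: 16 kushenol G
Conditions: HCl (1 M in MeOH/H2O 9:1), 40 °C, 2 h; then NaHCO3
Reagents that add atoms: none
Why: Acid-catalysed acetal methanolysis of the four aryl MOM ethers, the usual finish for MOM-protected 8-prenylflavonols; dilute acid at 40 °C is mild enough to spare the isopropenyl group, the tertiary alcohol and the allylic stereocentre.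

## Compound list

1 | 2,4,6-trihydroxyacetophenone | CC(=O)c1c(O)cc(O)cc1O | starting material
2 | prenyl bromide (1-bromo-3-methylbut-2-ene) | CC(C)=CCBr | starting material
3 | 1-[2,4,6-trihydroxy-3-(3-methylbut-2-en-1-yl)phenyl]ethan-1-one | CC(=O)c1c(O)cc(O)c(CC=C(C)C)c1O | intermediate
4 | 1-[2-hydroxy-4,6-bis(methoxymethoxy)-3-(3-methylbut-2-en-1-yl)phenyl]ethan-1-one | CC(=O)c1c(OCOC)cc(OCOC)c(CC=C(C)C)c1O | intermediate
5 | 2,2,2-trifluoroethyl acrylate | C=CC(=O)OCC(F)(F)F | starting material
6 | [2-acetyl-3,5-bis(methoxymethoxy)-6-(3-methylbut-2-en-1-yl)phenoxy]dimethylaluminium (not isolated) | CC(=O)c1c(OCOC)cc(OCOC)c(CC=C(C)C)c1O[Al](C)C | intermediate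
7 | {2-acetyl-3,5-bis(methoxymethoxy)-6-[(2R)-5-oxo-2-(prop-1-en-2-yl)-5-(2,2,2-trifluoroethoxy)pentyl]phenoxy}dimethylaluminium (not isolated) | C=C(C)[C@H](CCC(=O)OCC(F)(F)F)Cc1c(O[Al](C)C)c(C(C)=O)c(OCOC)cc1OCOC | intermediate
8 | 2,2,2-trifluoroethyl (4R)-4-{[3-acetyl-2-hydroxy-4,6-bis(methoxymethoxy)phenyl]methyl}-5-methylhex-5-enoate | C=C(C)[C@H](CCC(=O)OCC(F)(F)F)Cc1c(O)c(C(C)=O)c(OCOC)cc1OCOC | intermediate
9 | (5R)-5-{[3-acetyl-2-hydroxy-4,6-bis(methoxymethoxy)phenyl]methyl}-6-methylhept-6-en-2-one (not isolated; present as its bromomagnesium phenoxide) | C=C(C)[C@H](CCC(C)=O)Cc1c(O)c(C(C)=O)c(OCOC)cc1OCOC | intermediate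
10 | 1-{2-hydroxy-3-[(2R)-5-hydroxy-5-methyl-2-(prop-1-en-2-yl)hexyl]-4,6-bis(methoxymethoxy)phenyl}ethan-1-one | C=C(C)[C@H](CCC(C)(C)O)Cc1c(O)c(C(C)=O)c(OCOC)cc1OCOC | intermediate
11 | 2,4-dihydroxybenzaldehyde | O=Cc1ccc(O)cc1O | starting material
12 | 2,4-bis(methoxymethoxy)benzaldehyde | O=Cc1ccc(OCOC)cc1OCOC | intermediate
13 | (2E)-3-[2,4-bis(methoxymethoxy)phenyl]-1-{2-hydroxy-3-[(2R)-5-hydroxy-5-methyl-2-(prop-1-en-2-yl)hexyl]-4,6-bis(methoxymethoxy)phenyl}prop-2-en-1-one (chalcone, not isolated) | C=C(C)[C@H](CCC(C)(C)O)Cc1c(O)c(C(=O)/C=C/c2ccc(OCOC)cc2OCOC)c(OCOC)cc1OCOC | intermediate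
14 | 2-[2,4-bis(methoxymethoxy)phenyl]-3-hydroxy-8-[(2R)-5-hydroxy-5-methyl-2-(prop-1-en-2-yl)hexyl]-5,7-bis(methoxymethoxy)-2,3-dihydro-4H-chromen-4-one (2,3-trans, both C2/C3 diastereomers, not isolated) | C=C(C)[C@H](CCC(C)(C)O)Cc1c(OCOC)cc(OCOC)c2c1OC(c1ccc(OCOC)cc1OCOC)C(O)C2=O | intermediate
15 | 2-[2,4-bis(methoxymethoxy)phenyl]-3-hydroxy-8-[(2R)-5-hydroxy-5-methyl-2-(prop-1-en-2-yl)hexyl]-5,7-bis(methoxymethoxy)-4H-chromen-4-one | C=C(C)[C@H](CCC(C)(C)O)Cc1c(OCOC)cc(OCOC)c2c(=O)c(O)c(-c3ccc(OCOC)cc3OCOC)oc12 | intermediate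
16 | kushenol G, 2-(2,4-dihydroxyphenyl)-3,5,7-trihydroxy-8-[(2R)-5-hydroxy-5-methyl-2-(prop-1-en-2-yl)hexyl]-4H-chromen-4-one | C=C(C)[C@H](CCC(C)(C)O)Cc1c(O)cc(O)c2c(=O)c(O)c(-c3ccc(O)cc3O)oc12 | target

## Step count and risks

Total steps: 7. Longest linear sequence: 6 (steps 1, 2, 3, 4, 6, 7); step 5 is a one-step side branch.

**Step 3 (new enantioselective ene reaction).** Possible failures are low enantioselectivity, capture of the developing tertiary cation by an ortho oxygen (chroman), a second ene reaction at the new isopropenyl group, and catalyst inhibition by the Lewis-basic ketone and acetals. The fallback uses known chemistry, sets out from 4 and comes back at 8. The ene reaction is run without any chiral control, with Me2AlCl (2.2 equiv; the first equivalent forms the aluminium phenoxide) and 5 in CH2Cl2 at 0 °C → rt, which is the established alkylaluminium chloride acrylate ene reaction of trisubstituted alkenes. This gives the racemic trifluoroethyl ester F1. Its enantiomers are separated by preparative supercritical-fluid chromatography on amylose tris(3,5-dimethylphenylcarbamate), and the (R)-enantiomer is 8. The configuration is assigned by taking a sample through to 16 and comparing optical rotation and CD with natural kushenol G.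

**Step 6 (one-pot condensation and Algar–Flynn–Oyamada cyclisation).** The 6'-alkoxy group and the ortho-substituted ring B favour aurone formation, and the hindered condensation may be slow. The fallback sets out from 10 and 12 and comes back at 15; it separates ring closure from C3 oxygenation. Chalcone 13 is isolated after the KOH/EtOH condensation and cyclised by oxa-Michael addition (NaOAc, EtOH, reflux) to the flavanone F2. This is dehydrogenated at room temperature with IBX·4-methoxypyridine N-oxide in DMSO to the flavone F3. C3–H lithiation (LiN(iPr)2, 3 equiv, THF, −78 °C) and B(OMe)3 give the dimethyl flavon-3-ylboronate F4, which 30% H2O2/aq. NaOH at 0 °C oxidises to 15.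

**Step 7 (acidic removal of four MOM groups).** The freed 7-OH can add to the isopropenyl group (chroman), the tertiary alcohol can solvolyse, and alkene migration through the tertiary cation would erode the stereocentre. The fallback sets out from 15 and comes back at 16; it replaces Brønsted-acid solvolysis by buffered silyl transfer followed by desilylation. TMSOTf (10 equiv) and 2,2'-bipyridyl (15 equiv) in CH3CN at 0 °C → rt convert the aryl MOM ethers and both free hydroxyls into the hexakis(trimethylsilyl) ether F5, which citric acid in MeOH/H2O at rt hydrolyses to 16.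

## Further compounds

F1 | step 3 | racemic 2,2,2-trifluoroethyl 4-{[3-acetyl-2-hydroxy-4,6-bis(methoxymethoxy)phenyl]methyl}-5-methylhex-5-enoate | C=C(C)C(CCC(=O)OCC(F)(F)F)Cc1c(O)c(C(C)=O)c(OCOC)cc1OCOC
F2 | step 6 | 2-[2,4-bis(methoxymethoxy)phenyl]-8-[(2R)-5-hydroxy-5-methyl-2-(prop-1-en-2-yl)hexyl]-5,7-bis(methoxymethoxy)-2,3-dihydro-4H-chromen-4-one (both C2 epimers) | C=C(C)[C@H](CCC(C)(C)O)Cc1c(OCOC)cc(OCOC)c2c1OC(c1ccc(OCOC)cc1OCOC)CC2=O
F3 | step 6 | 2-[2,4-bis(methoxymethoxy)phenyl]-8-[(2R)-5-hydroxy-5-methyl-2-(prop-1-en-2-yl)hexyl]-5,7-bis(methoxymethoxy)-4H-chromen-4-one | C=C(C)[C@H](CCC(C)(C)O)Cc1c(OCOC)cc(OCOC)c2c(=O)cc(-c3ccc(OCOC)cc3OCOC)oc12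
F4 | step 6 | dimethyl {2-[2,4-bis(methoxymethoxy)phenyl]-8-[(2R)-5-hydroxy-5-methyl-2-(prop-1-en-2-yl)hexyl]-5,7-bis(methoxymethoxy)-4-oxo-4H-chromen-3-yl}boronate | C=C(C)[C@H](CCC(C)(C)O)Cc1c(OCOC)cc(OCOC)c2c(=O)c(B(OC)OC)c(-c3ccc(OCOC)cc3OCOC)oc12
F5 | step 7 | hexakis(trimethylsilyl) ether of kushenol G (3-O, 5-O, 7-O, 2'-O, 4'-O and side-chain O silylated) | C=C(C)[C@H](CCC(C)(C)O[Si](C)(C)C)Cc1c(O[Si](C)(C)C)cc(O[Si](C)(C)C)c2c(=O)c(O[Si](C)(C)C)c(-c3ccc(O[Si](C)(C)C)cc3O[Si](C)(C)C)oc12
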